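Readings and results were generated by integration with made-up constants; noise was put on by code.

The dusk run loses 0.0850 M of starting material in its first 2.0 min but less, 0.00200 M, between 14 min and 16 min, and this slowing is what to watch.

| flask | starting material | partner | time |
|---|---|---|---|
| dusk | 0.400 M | 0.800 M |  |
| summer | 0.400 M | 0.400 M |  |
| autumn | 0.800 M | 0.800 M |  |
| dawn | 0.400 M | 0.800 M | 32 min |

| dusk run: time / min | dusk run: [starting material] / M | summer run: time / min | summer run: [starting material] / M | autumn run: time / min | autumn run: [starting material] / M |
|---|---|---|---|---|---|
| 2.0 | 0.315 | 2.0 | 0.359 | 2.0 | 0.624 |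
| 4.0 | 0.260 | 4.0 | 0.315 | 4.0 | 0.529 |
| 6.0 | 0.224 | 6.0 | 0.284 | 6.0 | 0.465 |
| 8.0 | 0.198 | 8.0 | 0.265 | 8.0 | 0.428 |
| 10 | 0.175 | 10 | 0.250 | 10 | 0.404 |
| 12 | 0.165 | 12 | 0.234 | 12 | 0.388 |
| 14 | 0.151 | 14 | 0.230 | 14 | 0.370 |
| 16 | 0.149 | 16 | 0.225 | 16 | 0.364 |

(each reading ± 0.004 M)

- reaction order in [partner] at the outset, round the charge of the dusk run, defined at two percent of the starting material turned into product
- reaction order in [starting material] at the outset, round the charge of the dusk run, defined at two percent of the starting material turned into product (one fixed amount of product, the same in the runs compared)
- starting material in the dawn run at 32 min, as a share of the starting material charged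

- Overall: starting material + partner -> product.
- Constant volume, constant temperature.
- The analysis sees a species whether free or bound.
- "The second partner" is partner.
- An order is taken over about fifteen percent of the charge, up and down.

We write [S] and [R] for starting material and partner, S_c and R_c for their charges, and x for S_c minus [S], so that [R] is R_c minus x.

1. Main step by itself. Take the rate as k[S][R], with starting material the limiting reagent of the dusk run. This integrates to ln(([R]/[S])(S_c/R_c)) = k(R_c − S_c)t, and the first dusk reading gives k = 0.158 /M/min. The first loss in the autumn run over that in the dusk run gives an order in starting material of 1.05. The dusk loss over the summer loss gives an order in partner of 1.05. This step puts the dawn run at 7.07 % at 32 min. For the dusk run it gives 0.0888 M at 16 min, yet that run reads 0.149 M.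

2. Add the reverse step. Then the plateau ratio Q, x/([S][R]) read at the last point, should hold steady across charges if one product forms per turn. The dusk run reads Q = 3.07 /M, the summer run 3.46 /M and the autumn run 3.29 /M. The dawn run has the dusk charge, so Q returns 37.2 %.

3. Add the remaining drift. The last dusk readings still fall at 0.001000 M/min, though that slope carries a scatter of 0.002828 M/min. Carried to 32 min, it gives our figure of 33.2 %.

The forecast gives orders of 1 in partner and 1 in starting material, and 34 % for the dawn run, higher than our figure, on the ground that “the plateaus look like equilibrium rather than a dying reaction”.

The simulation gives orders of 1.0 in partner and 1.0 in starting material, and 32.5 % for the dawn run at 32 min.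

    starting material + partner ⇌ product + by-product (0.1470 /M/min, 2.586 /M/min)
    partner + by-product ⇌ reagent-by-product salt, settled at all times (43.70 /M)
    2 starting material → homo dimer (0.02184 /M/min)

The path to homo dimer moves the readings by 17 scatter units, root mean square. Counting each lost starting material as product, the dawn share gives Q = 3.92 /M, against 3.07 /M read in the dusk run. Put on the equal charges of the summer run, the dusk Q gives [S] = 0.233 M, and that run read 0.225 M at 16 min.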